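**Plan**

- Numbering used: lactone ring O1, C2 (quaternary, bears CO2H), C3, C4, C5 (C=O); C1' is the side-chain CH(CO2H) on C2. The retrosynthesis cuts, in this order: the ester bond between the chain oxygen and C1 of (R)-malic acid; ring bonds O1–C2 and C3–C4 together; the C2 carboxyl back to a CH2–O held in a temporary γ-lactone with the C1' carboxyl; the C1'–allyl bond of an Evans alkylation.
- Enabling feature: C2 is a fully substituted carbon that carries both ring O1 and ring CH2 C3, so the lactone is the (3+2) adduct of a carboxymethyl unit (C4, C5, O1) across a C2=C3 methylene. The vicinal carboxyls on C2 and C1' let that methylene sit exocyclic on a five-membered template ring next to the C1' stereocentre.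
- Forward order: chain acid → imide → allylation → aldehyde → enal → temporary methylene lactone (ring A) → spiro-annulation builds the target lactone (ring B) → ring A is opened and its CH2O oxidised to CO2H, ring B recloses → desilylation → malate ester.
- Stereochemistry: C1' (R) from the (S)-4-benzyloxazolidinone auxiliary; C2 (R) relayed from C1' in the spiro-annulation (ring closure anti to the decyl chain on ring A); the malate (R) centre is bought as (R)-malic acid.

Key step: step 7

Remark: 12-hydroxydodecanoic acid, (S)-4-benzyl-1,3-oxazolidin-2-one and (R)-malic acid are taken as commercial; everything else is a common reagent.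

**Route**

Step 1
Reactants: 1 12-hydroxydodecanoic acid
Product: 3 12-(tert-butyldiphenylsilyloxy)dodecanoic acid, via tert-butyldiphenylsilyl 12-(tert-butyldiphenylsilyloxy)dodecanoate 2 (not isolated)
Conditions: TBDPSCl (2.2 equiv), imidazole, DMF, 0 °C → rt; then K2CO3, MeOH/THF/H2O, rt; 1 M HCl to pH 3
Reagents that add atoms: tert-butyldiphenylsilyl chloride (CC(C)(C)[Si](Cl)(c1ccccc1)c1ccccc1)
Why: Silylation of both OH groups followed by selective hydrolysis of the far more labile silyl ester (standard silyl ether protection) should leave only the primary TBDPS ether, which is robust enough for the enolate, oxidant and acid steps up to step 9.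

Step 2
Reactants: 3 12-(tert-butyldiphenylsilyloxy)dodecanoic acid; 4 (S)-4-benzyl-1,3-oxazolidin-2-one
Product: 6 (S)-4-benzyl-3-[12-(tert-butyldiphenylsilyloxy)dodecanoyl]-1,3-oxazolidin-2-one, via 12-(tert-butyldiphenylsilyloxy)dodecanoic pivalic anhydride 5 (not isolated)
Conditions: PivCl, Et3N, THF, −20 °C; then LiCl and 4, −20 °C → rt
Reagents that add atoms: none
Why: N-Acylation of the Evans auxiliary through the mixed pivalic anhydride (LiCl/Et3N one-pot protocol) is a standard way to load a long-chain acid onto the oxazolidinone.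

Step 3
Reactants: 6 (S)-4-benzyl-3-[12-(tert-butyldiphenylsilyloxy)dodecanoyl]-1,3-oxazolidin-2-one
Product: 8 (S)-4-benzyl-3-[(2R)-2-allyl-12-(tert-butyldiphenylsilyloxy)dodecanoyl]-1,3-oxazolidin-2-one, via sodium (Z)-imide enolate 7 (not isolated)
Conditions: NaN(SiMe3)2, THF, −78 °C; then allyl iodide, −78 → −45 °C
Reagents that add atoms: allyl iodide (C=CCI)
Why: Evans asymmetric alkylation, in which the chelated (Z)-enolate 7 is attacked by allyl iodide on the face opposite the 4-benzyl group, should set the (R) centre that becomes C1' of the target.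

Step 4
Reactants: 8 (S)-4-benzyl-3-[(2R)-2-allyl-12-(tert-butyldiphenylsilyloxy)dodecanoyl]-1,3-oxazolidin-2-one
Product: 10 (3R)-4-[(S)-4-benzyl-2-oxo-1,3-oxazolidin-3-yl]-3-[10-(tert-butyldiphenylsilyloxy)decyl]-4-oxobutanal, via 1,2,4-trioxolane (ozonide) of the allyl group 9 (not isolated)
Conditions: O3, CH2Cl2, −78 °C; then PPh3, −78 °C → rt
Reagents that add atoms: ozone ([O-][O+]=O)
Why: Ozonolysis with reductive work-up should cleave the terminal alkene to the aldehyde under neutral conditions that leave the imide, the silyl ether and the stereocentre untouched.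

Step 5
Reactants: 10 (3R)-4-[(S)-4-benzyl-2-oxo-1,3-oxazolidin-3-yl]-3-[10-(tert-butyldiphenylsilyloxy)decyl]-4-oxobutanal
Product: 12 (3R)-4-[(S)-4-benzyl-2-oxo-1,3-oxazolidin-3-yl]-3-[10-(tert-butyldiphenylsilyloxy)decyl]-2-methylene-4-oxobutanal, via 2-(dimethylaminomethyl) Mannich base of aldehyde 10 11 (not isolated)
Conditions: Me2N=CH2 I (Eschenmoser's salt), Et3N, CH2Cl2, rt
Reagents that add atoms: N,N-dimethylmethyleneiminium iodide (C=[N+](C)C.[I-])
Why: Eschenmoser methylenation (Mannich reaction of the aldehyde with the iminium salt, then amine-promoted β-elimination of dimethylamine) should install the 1,1-disubstituted alkene, the imide α-hydrogen being kinetically non-acidic.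

Step 6
Reactants: 12 (3R)-4-[(S)-4-benzyl-2-oxo-1,3-oxazolidin-3-yl]-3-[10-(tert-butyldiphenylsilyloxy)decyl]-2-methylene-4-oxobutanal
Product: 14 (3R)-3-[10-(tert-butyldiphenylsilyloxy)decyl]-4-methylenedihydrofuran-2(3H)-one, via (S)-4-benzyl-3-[(2R)-12-(tert-butyldiphenylsilyloxy)-2-(3-hydroxyprop-1-en-2-yl)dodecanoyl]-1,3-oxazolidin-2-one 13 (not isolated)
Conditions: NaBH4, CeCl3·7H2O, MeOH/THF, −40 → 0 °C; then rt; aq. NH4Cl
Reagents that add atoms: none
Why: Luche 1,2-reduction of the enal gives the allylic alcohol 13, whose oxygen should attack the exocyclic imide carbonyl in a five-membered ring closure and release the auxiliary, the low temperature and buffered quench keeping the exocyclic alkene from migrating into conjugation.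

Step 7
Reactants: 14 (3R)-3-[10-(tert-butyldiphenylsilyloxy)decyl]-4-methylenedihydrofuran-2(3H)-one
Product: 16 (5R,9R)-9-[10-(tert-butyldiphenylsilyloxy)decyl]-1,7-dioxaspiro[4.4]nonane-2,8-dione, via (5R,9R)-9-[10-(tert-butyldiphenylsilyloxy)decyl]-2,8-dioxo-1,7-dioxaspiro[4.4]nonane-3-carboxylic acid 15 (not isolated)
Conditions: Mn(OAc)3·2H2O (2.2 equiv), malonic acid (5 equiv), AcOH, no added base, 30 °C; aqueous work-up; then wet DMSO, 120 °C
Reagents that add atoms: malonic acid (OC(=O)CC(=O)O)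
Why: Malonate bound to Mn(OAc)3 enolises and is oxidised by trivalent manganese to an electrophilic malonyl radical, which adds to the CH2 terminus of the exocyclic alkene of 14 (C–C bond); the tertiary ring radical is then oxidised by a second trivalent manganese and captured by the carboxylate oxygen (C–O bond) to give the spiro α-carboxy lactone 15, which loses CO2 on heating. The closest known reaction type is the Mn(OAc)3-mediated oxidative radical carbolactonisation of 1,1-disubstituted alkenes with carboxylic acids, in its mild malonic acid variant. The new five-membered lactone closes as the second event of this formal (3+2) annulation, by attack of the carboxylate oxygen on the oxidised tertiary carbon, which thereby becomes the spiro atom. The only new stereocentre, the spiro carbon, is controlled by the adjacent chain-bearing centre of the temporary lactone: the oxygen should close on the ring face anti to the decyl chain, which is the (5R) configuration the target needs. The step needs regioselectivity (secured by the 1,1-disubstituted alkene, whose CH2 end alone leads to a tertiary radical), facial selectivity (secured by the five-membered template) and a single annulation (secured by excess malonic acid and limiting Mn(OAc)3), and the near-ambient, base-free medium should keep the exocyclic double bond in place until it reacts.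

Step 8
Reactants: 16 (5R,9R)-9-[10-(tert-butyldiphenylsilyloxy)decyl]-1,7-dioxaspiro[4.4]nonane-2,8-dione
Product: 19 (2R)-2-[(1R)-11-(tert-butyldiphenylsilyloxy)-1-carboxyundecyl]-5-oxotetrahydrofuran-2-carboxylic acid, via dilithium (2R,3R)-2-[10-(tert-butyldiphenylsilyloxy)decyl]-3-hydroxy-3-(hydroxymethyl)hexanedioate 17 (not isolated), via (3R,4R)-14-(tert-butyldiphenylsilyloxy)-3-hydroxytetradecane-1,3,4-tricarboxylic acid 18 (not isolated)
Conditions: LiOH, THF/H2O, 0 °C → rt; then NaH2PO4 buffer (pH 6.7), MeCN, TEMPO (cat.), NaClO2, NaOCl (cat.), 35 °C; then 1 M HCl to pH 1, EtOAc; cat. TsOH, toluene, 40 °C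
Reagents that add atoms: lithium hydroxide ([Li+].[OH-]); sodium chlorite ([Na+].[O-]Cl=O)
Why: Hydroxide opens both lactones, the TEMPO-catalysed chlorite oxidation (Anelli-type, known for a primary alcohol beside a tertiary carbinol) should turn the freed CH2OH into CO2H without touching the tertiary alcohol, and acid recloses the only possible γ-lactone, so that both stereocentres pass through unchanged.

Step 9
Reactants: 19 (2R)-2-[(1R)-11-(tert-butyldiphenylsilyloxy)-1-carboxyundecyl]-5-oxotetrahydrofuran-2-carboxylic acid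
Product: 20 (2R)-2-[(1R)-1-carboxy-11-hydroxyundecyl]-5-oxotetrahydrofuran-2-carboxylic acid
Conditions: HF·pyridine, THF/pyridine, 0 °C → rt
Reagents that add atoms: none
Why: Fluoride-mediated desilylation under non-basic conditions should free the primary alcohol without opening the lactone or epimerising the centre beside it.

Step 10
Reactants: 21 (R)-malic acid
Product: 22 (3R)-2,5-dioxotetrahydrofuran-3-yl trifluoroacetate [(R)-2-(trifluoroacetoxy)succinic anhydride]
Conditions: (CF3CO)2O (neat), 0 °C → rt; evaporate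
Reagents that add atoms: trifluoroacetic anhydride (FC(F)(F)C(=O)OC(=O)C(F)(F)F)
Why: Trifluoroacetic anhydride both O-acylates the hydroxyl and dehydrates the diacid to the cyclic anhydride (a known activation of malic acid), with no bond to the stereocentre broken.

Step 11
Reactants: 20 (2R)-2-[(1R)-1-carboxy-11-hydroxyundecyl]-5-oxotetrahydrofuran-2-carboxylic acid; 22 (3R)-2,5-dioxotetrahydrofuran-3-yl trifluoroacetate
Product: 24 (2R)-2-[(1R)-1-carboxy-11-{[(2R)-3-carboxy-2-hydroxypropanoyl]oxy}undecyl]-5-oxotetrahydrofuran-2-carboxylic acid (target), via O-trifluoroacetyl derivative of the target 23 (not isolated)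
Conditions: 22 (3 equiv), THF, 0 °C → rt; then H2O, rt; reverse-phase chromatography
Reagents that add atoms: none
Why: Alcoholysis of the unsymmetrical anhydride should occur at the carbonyl next to the electron-withdrawing trifluoroacetoxy group (the known route to malic acid 1-monoesters), giving the ester at the hydroxy-bearing end with the β-carboxyl free, and the labile trifluoroacetate is hydrolysed in water.

**Compound list**

1 | 12-hydroxydodecanoic acid | OCCCCCCCCCCCC(=O)O | starting material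
2 | tert-butyldiphenylsilyl 12-(tert-butyldiphenylsilyloxy)dodecanoate | CC(C)(C)[Si](c1ccccc1)(c1ccccc1)OCCCCCCCCCCCC(=O)O[Si](c1ccccc1)(c1ccccc1)C(C)(C)C | intermediate
3 | 12-(tert-butyldiphenylsilyloxy)dodecanoic acid | CC(C)(C)[Si](c1ccccc1)(c1ccccc1)OCCCCCCCCCCCC(=O)O | intermediate
4 | (S)-4-benzyl-1,3-oxazolidin-2-one | O=C1OC[C@H](Cc2ccccc2)N1 | starting material
5 | 12-(tert-butyldiphenylsilyloxy)dodecanoic pivalic anhydride | CC(C)(C)[Si](c1ccccc1)(c1ccccc1)OCCCCCCCCCCCC(=O)OC(=O)C(C)(C)C | intermediate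
6 | (S)-4-benzyl-3-[12-(tert-butyldiphenylsilyloxy)dodecanoyl]-1,3-oxazolidin-2-one | CC(C)(C)[Si](c1ccccc1)(c1ccccc1)OCCCCCCCCCCCC(=O)N1[C@@H](Cc2ccccc2)COC1=O | intermediate
7 | sodium (Z)-enolate of imide 6 | CC(C)(C)[Si](c1ccccc1)(c1ccccc1)OCCCCCCCCCC/C=C(\[O-])N1[C@@H](Cc2ccccc2)COC1=O.[Na+] | intermediate
8 | (S)-4-benzyl-3-[(2R)-2-allyl-12-(tert-butyldiphenylsilyloxy)dodecanoyl]-1,3-oxazolidin-2-one | CC(C)(C)[Si](c1ccccc1)(c1ccccc1)OCCCCCCCCCC[C@@H](C(=O)N1[C@@H](Cc2ccccc2)COC1=O)CC=C | intermediate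
9 | 1,2,4-trioxolane (ozonide) of the allyl group of 8, mixture at the ozonide carbon | CC(C)(C)[Si](c1ccccc1)(c1ccccc1)OCCCCCCCCCC[C@@H](C(=O)N1[C@@H](Cc2ccccc2)COC1=O)CC1OCOO1 | intermediate
10 | (3R)-4-[(S)-4-benzyl-2-oxo-1,3-oxazolidin-3-yl]-3-[10-(tert-butyldiphenylsilyloxy)decyl]-4-oxobutanal | CC(C)(C)[Si](c1ccccc1)(c1ccccc1)OCCCCCCCCCC[C@@H](C(=O)N1[C@@H](Cc2ccccc2)COC1=O)CC=O | intermediate
11 | 2-(dimethylaminomethyl) Mannich base of aldehyde 10, mixture at the new centre | CC(C)(C)[Si](c1ccccc1)(c1ccccc1)OCCCCCCCCCC[C@@H](C(=O)N1[C@@H](Cc2ccccc2)COC1=O)C(CN(C)C)C=O | intermediate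
12 | (3R)-4-[(S)-4-benzyl-2-oxo-1,3-oxazolidin-3-yl]-3-[10-(tert-butyldiphenylsilyloxy)decyl]-2-methylene-4-oxobutanal | CC(C)(C)[Si](c1ccccc1)(c1ccccc1)OCCCCCCCCCC[C@@H](C(=O)N1[C@@H](Cc2ccccc2)COC1=O)C(=C)C=O | intermediate
13 | (S)-4-benzyl-3-[(2R)-12-(tert-butyldiphenylsilyloxy)-2-(3-hydroxyprop-1-en-2-yl)dodecanoyl]-1,3-oxazolidin-2-one | CC(C)(C)[Si](c1ccccc1)(c1ccccc1)OCCCCCCCCCC[C@@H](C(=O)N1[C@@H](Cc2ccccc2)COC1=O)C(=C)CO | intermediate
14 | (3R)-3-[10-(tert-butyldiphenylsilyloxy)decyl]-4-methylenedihydrofuran-2(3H)-one | CC(C)(C)[Si](c1ccccc1)(c1ccccc1)OCCCCCCCCCC[C@H]1C(=O)OCC1=C | intermediate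
15 | (5R,9R)-9-[10-(tert-butyldiphenylsilyloxy)decyl]-2,8-dioxo-1,7-dioxaspiro[4.4]nonane-3-carboxylic acid, mixture at C3 | CC(C)(C)[Si](c1ccccc1)(c1ccccc1)OCCCCCCCCCC[C@H]1C(=O)OC[C@@]12CC(C(=O)O)C(=O)O2 | intermediate
16 | (5R,9R)-9-[10-(tert-butyldiphenylsilyloxy)decyl]-1,7-dioxaspiro[4.4]nonane-2,8-dione | CC(C)(C)[Si](c1ccccc1)(c1ccccc1)OCCCCCCCCCC[C@H]1C(=O)OC[C@@]12CCC(=O)O2 | intermediate
17 | dilithium (2R,3R)-2-[10-(tert-butyldiphenylsilyloxy)decyl]-3-hydroxy-3-(hydroxymethyl)hexanedioate | CC(C)(C)[Si](c1ccccc1)(c1ccccc1)OCCCCCCCCCC[C@@H](C(=O)[O-])[C@@](O)(CO)CCC(=O)[O-].[Li+].[Li+] | intermediate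
18 | (3R,4R)-14-(tert-butyldiphenylsilyloxy)-3-hydroxytetradecane-1,3,4-tricarboxylic acid | CC(C)(C)[Si](c1ccccc1)(c1ccccc1)OCCCCCCCCCC[C@@H](C(=O)O)[C@@](O)(C(=O)O)CCC(=O)O | intermediate
19 | (2R)-2-[(1R)-11-(tert-butyldiphenylsilyloxy)-1-carboxyundecyl]-5-oxotetrahydrofuran-2-carboxylic acid | CC(C)(C)[Si](c1ccccc1)(c1ccccc1)OCCCCCCCCCC[C@@H](C(=O)O)[C@@]1(C(=O)O)CCC(=O)O1 | intermediate
20 | (2R)-2-[(1R)-1-carboxy-11-hydroxyundecyl]-5-oxotetrahydrofuran-2-carboxylic acid | OCCCCCCCCCC[C@@H](C(=O)O)[C@@]1(C(=O)O)CCC(=O)O1 | intermediate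
21 | (R)-malic acid | O=C(O)C[C@@H](O)C(=O)O | starting material
22 | (3R)-2,5-dioxotetrahydrofuran-3-yl trifluoroacetate | O=C1C[C@@H](OC(=O)C(F)(F)F)C(=O)O1 | intermediate
23 | (2R)-2-[(1R)-1-carboxy-11-{[(2R)-3-carboxy-2-(trifluoroacetoxy)propanoyl]oxy}undecyl]-5-oxotetrahydrofuran-2-carboxylic acid | O=C(O)C[C@@H](OC(=O)C(F)(F)F)C(=O)OCCCCCCCCCC[C@@H](C(=O)O)[C@@]1(C(=O)O)CCC(=O)O1 | intermediate
24 | (2R)-2-[(1R)-1-carboxy-11-{[(2R)-3-carboxy-2-hydroxypropanoyl]oxy}undecyl]-5-oxotetrahydrofuran-2-carboxylic acid | O=C(O)C[C@@H](O)C(=O)OCCCCCCCCCC[C@@H](C(=O)O)[C@@]1(C(=O)O)CCC(=O)O1 | target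

**Step count and risks**

Total step count: 11. Longest linear sequence: 10 steps (steps 1–9 and 11, from 12-hydroxydodecanoic acid); step 10 is a one-step branch.

Steps most likely to fail:

1. Step 7 (key step). The carboxylate may close on the wrong ring face (poor facial selectivity), a second annulation may consume the malonyl lactone, or the exocyclic double bond may migrate into the ring before the radical adds. The fallback sets out from 14 and returns at 16, and builds the same two ring bonds stepwise by polar chemistry. OsO4 (cat.)/N-methylmorpholine N-oxide dihydroxylation of 14, expected anti to the decyl chain, gives the 4-hydroxy-4-(hydroxymethyl) lactone F1. TEMPO/PhI(OAc)2 oxidises only its primary alcohol to the hydroxy aldehyde F2. A Wittig reaction with Ph3P=CHCO2Me gives the (E)-enoate F3. Hydrogenation over Pd/C gives the saturated hydroxy ester F4, which closes to 16 with cat. TsOH and loss of methanol.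

2. Step 8. The oxidation is run on an open-chain polyanion, so cleavage or over-oxidation of the tertiary/primary glycol, or incomplete reclosure of the lactone, may erode the material. The fallback sets out from 16 and returns at 19, and moves the oxidation onto a neutral, extractable lactone. After the LiOH opening to 17, the carboxylates are alkylated with BnBr in DMF to give the dibenzyl ester diol F5. Cat. camphorsulfonic acid closes the tertiary hydroxyl onto the unhindered propanoate ester, with loss of benzyl alcohol, to give the hydroxymethyl lactone benzyl ester F6. TEMPO/PhI(OAc)2 in MeCN/H2O oxidises the primary alcohol to the lactone acid benzyl ester F7, and hydrogenolysis over Pd/C gives 19.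

3. Step 11. The alcohol may attack the wrong anhydride carbonyl, or acyl groups may exchange with the two free carboxyls of 20 (loss of regiocontrol), and the resulting triacid mixture would be hard to separate. The fallback sets out from 19 and returns at 24, with the carboxyls masked and a regiodefined malate. BnBr/KHCO3 in DMF gives the dibenzyl ester F8; HF·pyridine gives the alcohol F9; MsCl/Et3N gives the mesylate F10. (R)-Malic acid 4-benzyl ester F11 is made from D-aspartic acid 4-benzyl ester by NaNO2/aq. H2SO4 deamination with retention. Its cesium carboxylate (Cs2CO3, DMF, 40 °C) is alkylated by F10 to give the tribenzyl ester F12, and hydrogenolysis over Pd/C gives 24.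

**Further compounds**

F1 | step 7 | (3R)-3-[10-(tert-butyldiphenylsilyloxy)decyl]-4-hydroxy-4-(hydroxymethyl)dihydrofuran-2(3H)-one, hydroxyl trans to the chain | CC(C)(C)[Si](c1ccccc1)(c1ccccc1)OCCCCCCCCCC[C@H]1C(=O)OC[C@@]1(O)CO
F2 | step 7 | 4-formyl-4-hydroxy analogue of F1 (hydroxy aldehyde), same configuration | CC(C)(C)[Si](c1ccccc1)(c1ccccc1)OCCCCCCCCCC[C@H]1C(=O)OC[C@@]1(O)C=O
F3 | step 7 | methyl (E)-3-{4-[10-(tert-butyldiphenylsilyloxy)decyl]-3-hydroxy-5-oxotetrahydrofuran-3-yl}acrylate, same configuration | CC(C)(C)[Si](c1ccccc1)(c1ccccc1)OCCCCCCCCCC[C@H]1C(=O)OC[C@@]1(O)/C=C/C(=O)OC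
F4 | step 7 | methyl 3-{4-[10-(tert-butyldiphenylsilyloxy)decyl]-3-hydroxy-5-oxotetrahydrofuran-3-yl}propanoate, same configuration | CC(C)(C)[Si](c1ccccc1)(c1ccccc1)OCCCCCCCCCC[C@H]1C(=O)OC[C@@]1(O)CCC(=O)OC
F5 | step 8 | dibenzyl (2R,3R)-2-[10-(tert-butyldiphenylsilyloxy)decyl]-3-hydroxy-3-(hydroxymethyl)hexanedioate | CC(C)(C)[Si](c1ccccc1)(c1ccccc1)OCCCCCCCCCC[C@@H](C(=O)OCc1ccccc1)[C@@](O)(CO)CCC(=O)OCc1ccccc1
F6 | step 8 | benzyl (2R)-12-(tert-butyldiphenylsilyloxy)-2-[(2R)-2-(hydroxymethyl)-5-oxotetrahydrofuran-2-yl]dodecanoate | CC(C)(C)[Si](c1ccccc1)(c1ccccc1)OCCCCCCCCCC[C@@H](C(=O)OCc1ccccc1)[C@@]1(CO)CCC(=O)O1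
F7 | step 8 | (2R)-2-[(1R)-1-(benzyloxycarbonyl)-11-(tert-butyldiphenylsilyloxy)undecyl]-5-oxotetrahydrofuran-2-carboxylic acid | CC(C)(C)[Si](c1ccccc1)(c1ccccc1)OCCCCCCCCCC[C@@H](C(=O)OCc1ccccc1)[C@@]1(C(=O)O)CCC(=O)O1
F8 | step 11 | benzyl (2R)-2-[(1R)-1-(benzyloxycarbonyl)-11-(tert-butyldiphenylsilyloxy)undecyl]-5-oxotetrahydrofuran-2-carboxylate | CC(C)(C)[Si](c1ccccc1)(c1ccccc1)OCCCCCCCCCC[C@@H](C(=O)OCc1ccccc1)[C@@]1(C(=O)OCc2ccccc2)CCC(=O)O1
F9 | step 11 | benzyl (2R)-2-[(1R)-1-(benzyloxycarbonyl)-11-hydroxyundecyl]-5-oxotetrahydrofuran-2-carboxylate | OCCCCCCCCCC[C@@H](C(=O)OCc1ccccc1)[C@@]1(C(=O)OCc2ccccc2)CCC(=O)O1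
F10 | step 11 | benzyl (2R)-2-[(1R)-1-(benzyloxycarbonyl)-11-(methylsulfonyloxy)undecyl]-5-oxotetrahydrofuran-2-carboxylate | CS(=O)(=O)OCCCCCCCCCC[C@@H](C(=O)OCc1ccccc1)[C@@]1(C(=O)OCc2ccccc2)CCC(=O)O1
F11 | step 11 | (R)-malic acid 4-benzyl ester | O=C(OCc1ccccc1)C[C@@H](O)C(=O)O
F12 | step 11 | tribenzyl ester of the target (both ring-side carboxyls and the malate β-carboxyl as benzyl esters) | O=C(OCc1ccccc1)C[C@@H](O)C(=O)OCCCCCCCCCC[C@@H](C(=O)OCc1ccccc1)[C@@]1(C(=O)OCc2ccccc2)CCC(=O)O1
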